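**Retrosynthetic overview**
1. Irigenin 9 ⇐ tribenzyl ether 8 by global O-debenzylation.
2. Key cut: the C3–C1' bond of the pyranone (ring C) is traced back to the C2–C1' bond of flavanone 7. An iodine(III)-induced 2,3-shift of the B ring copies the isoflavone-synthase step; it is invited by the 3-hydroxy-4,5-dimethoxyphenyl ring on C3, whose C4'–OMe is para to the migrating carbon.
3. 7 ⇐ chalcone 6 (oxa-Michael, O1–C2 closure of ring C) ⇐ acetophenone 4 + aldehyde 5 (Claisen–Schmidt, Cα=Cβ).
4. 4 ⇐ 1 by Elbs para-hydroxylation and O-methylation. This puts the OMe on the future C6 and leaves only the future O1 hydroxyl free, so 6-OMe versus 8-OMe is fixed.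
5. Ring order: rings A and B are bought, ring C is closed in step 4 and re-wired in step 5.

Key step: step 5

Remark: irigenin has no stereocentre, so the "single enantiomer" is the compound itself. Flavanone 7 is used as the racemate because its only stereocentre (C2) is destroyed in step 5. Benzyl ethers 1 and 5 are taken as catalogue compounds.

**Step 1**
Reactants: 1 1-[2,4-bis(benzyloxy)-6-hydroxyphenyl]ethan-1-one
Product: 3 1-[2,4-bis(benzyloxy)-3,6-dihydroxyphenyl]ethan-1-one, via potassium aryl sulfate 2 (not isolated)
Conditions: K2S2O8, aq KOH, pyridine, 0 °C to rt; then aq HCl, Na2SO3, 80 °C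
Reagents that add atoms: potassium peroxydisulfate, [K+].[K+].[O-]S(=O)(=O)OOS(=O)(=O)[O-]
Why: Elbs persulfate oxidation, in which the phenoxide of 1 attacks a peroxide oxygen through the ring carbon para to the free hydroxyl (the only para position, between the two benzyloxy groups), and acid hydrolysis of the aryl sulfate 2 then frees the hydroquinone, a sequence with close precedent on benzyl-protected phloroacetophenones.

**Step 2**
Reactants: 3 1-[2,4-bis(benzyloxy)-3,6-dihydroxyphenyl]ethan-1-one
Product: 4 1-[2,4-bis(benzyloxy)-6-hydroxy-3-methoxyphenyl]ethan-1-one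
Conditions: Me2SO4 (1.05 equiv), K2CO3, acetone, reflux
Reagents that add atoms: dimethyl sulfate, COS(=O)(=O)OC
Why: Williamson ether synthesis made site-selective by hydrogen bonding, since the 6-OH is held in a chelate with the acetyl carbonyl and is far less nucleophilic than the new non-chelated 3-OH, so one equivalent of dimethyl sulfate should methylate only the latter.

**Step 3**
Reactants: 4 1-[2,4-bis(benzyloxy)-6-hydroxy-3-methoxyphenyl]ethan-1-one; 5 3-(benzyloxy)-4,5-dimethoxybenzaldehyde
Product: 6 (2E)-1-[2,4-bis(benzyloxy)-6-hydroxy-3-methoxyphenyl]-3-[3-(benzyloxy)-4,5-dimethoxyphenyl]prop-2-en-1-one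
Conditions: KOH, EtOH–H2O, rt, 48 h; then dilute HCl, filtration
Reagents that add atoms: none
Why: Claisen–Schmidt condensation of the methyl ketone enolate with a non-enolisable aldehyde followed by E1cB dehydration, which should give the conjugated chalcone with the thermodynamically preferred E geometry.

**Step 4**
Reactants: 6 (2E)-1-[2,4-bis(benzyloxy)-6-hydroxy-3-methoxyphenyl]-3-[3-(benzyloxy)-4,5-dimethoxyphenyl]prop-2-en-1-one
Product: 7 rac-5,7-bis(benzyloxy)-2-[3-(benzyloxy)-4,5-dimethoxyphenyl]-6-methoxy-2,3-dihydro-4H-chromen-4-one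
Conditions: NaOAc, EtOH, reflux
Reagents that add atoms: none
Why: intramolecular 6-endo-trig oxa-Michael addition of the only free phenol to the enone closes ring C through O1–C2, the equilibrium lying on the flavanone side because the 6'-benzyloxy group twists the chalcone out of conjugation, and the new C2 stereocentre forms as the racemate, which is sufficient because step 5 removes it.

**Step 5**
Reactants: 7 rac-5,7-bis(benzyloxy)-2-[3-(benzyloxy)-4,5-dimethoxyphenyl]-6-methoxy-2,3-dihydro-4H-chromen-4-one
Product: 8 5,7-bis(benzyloxy)-3-[3-(benzyloxy)-4,5-dimethoxyphenyl]-6-methoxy-4H-chromen-4-one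
Conditions: PhI(OH)OTs (1.2 equiv), MeCN, reflux
Reagents that add atoms: none
Why: Acid-promoted enolisation of the C4 ketone towards C3 and attack of the enol on iodine(III) place a PhI(OTs) group on C3 trans to the C2 aryl group; in the diaxial conformer the B ring lies antiperiplanar to the C3–I bond and shifts from C2 to C3 through a bridged phenonium ion as iodobenzene departs, the positive charge ending on C2 as an oxocarbenium ion stabilised by O1, and loss of the C3 proton then gives the C2=C3 bond of the chromone. The closest known reaction type is the hypervalent-iodine (or thallium(III)) mediated oxidative 2,3-aryl migration of flavanones to isoflavones, the laboratory counterpart of the isoflavone-synthase step of the biosynthesis. No ring is closed (ring C is carried through intact while the C2–C1' bond is exchanged for C3–C1') and no stereocentre is created, the racemic C2 centre of 7 being erased. The step needs migration to win over loss of the C2 proton (flavone), over tosylate capture at C3 and over oxidation of the arenes: the para-methoxy group at C4' makes the B ring a good bridging group, the O1 lone pair drives the shift, acetonitrile offers no nucleophile, and the absence of any free phenol (the p-methoxyphenol of ring A is tied up as O1 and as benzyl ethers) keeps iodine(III) away from quinone formation.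

**Step 6**
Reactants: 8 5,7-bis(benzyloxy)-3-[3-(benzyloxy)-4,5-dimethoxyphenyl]-6-methoxy-4H-chromen-4-one
Product: 9 irigenin, 5,7-dihydroxy-3-(3-hydroxy-4,5-dimethoxyphenyl)-6-methoxy-4H-chromen-4-one
Conditions: H2 (1 atm), 10% Pd/C, THF–MeOH, rt, stopped after uptake of 3 equiv
Reagents that add atoms: none
Why: catalytic hydrogenolysis of the three benzylic C–O bonds at balloon pressure should be faster than saturation of the trisubstituted, donor-substituted C2=C3 bond of the vinylogous ester, so all three phenols are freed in one operation while the methyl ethers stay untouched.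

**Compound list**
1 | 1-[2,4-bis(benzyloxy)-6-hydroxyphenyl]ethan-1-one | CC(=O)c1c(O)cc(OCc2ccccc2)cc1OCc1ccccc1 | starting material
2 | potassium 3-acetyl-2,6-bis(benzyloxy)-4-hydroxyphenyl sulfate | CC(=O)c1c(O)cc(OCc2ccccc2)c(OS(=O)(=O)[O-])c1OCc1ccccc1.[K+] | intermediate
3 | 1-[2,4-bis(benzyloxy)-3,6-dihydroxyphenyl]ethan-1-one | CC(=O)c1c(O)cc(OCc2ccccc2)c(O)c1OCc1ccccc1 | intermediate
4 | 1-[2,4-bis(benzyloxy)-6-hydroxy-3-methoxyphenyl]ethan-1-one | CC(=O)c1c(O)cc(OCc2ccccc2)c(OC)c1OCc1ccccc1 | intermediate
5 | 3-(benzyloxy)-4,5-dimethoxybenzaldehyde | COc1cc(C=O)cc(OCc2ccccc2)c1OC | starting material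
6 | (2E)-1-[2,4-bis(benzyloxy)-6-hydroxy-3-methoxyphenyl]-3-[3-(benzyloxy)-4,5-dimethoxyphenyl]prop-2-en-1-one | COc1cc(/C=C/C(=O)c2c(O)cc(OCc3ccccc3)c(OC)c2OCc2ccccc2)cc(OCc2ccccc2)c1OC | intermediate
7 | rac-5,7-bis(benzyloxy)-2-[3-(benzyloxy)-4,5-dimethoxyphenyl]-6-methoxy-2,3-dihydro-4H-chromen-4-one (racemate, C2 unspecified) | COc1cc(C2CC(=O)c3c(O2)cc(OCc4ccccc4)c(OC)c3OCc3ccccc3)cc(OCc2ccccc2)c1OC | intermediate
8 | 5,7-bis(benzyloxy)-3-[3-(benzyloxy)-4,5-dimethoxyphenyl]-6-methoxy-4H-chromen-4-one | COc1cc(-c2coc3cc(OCc4ccccc4)c(OC)c(OCc4ccccc4)c3c2=O)cc(OCc2ccccc2)c1OC | intermediate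
9 | irigenin, 5,7-dihydroxy-3-(3-hydroxy-4,5-dimethoxyphenyl)-6-methoxy-4H-chromen-4-one | COc1cc(-c2coc3cc(O)c(OC)c(O)c3c2=O)cc(O)c1OC | target

**Step count and risks**
Total step count: 6. Longest linear sequence: 6 steps (1 to 9).

Steps most likely to fail:

1. Step 5. The C3-iodanyl ketone may lose the C2 proton (dehydrogenation to the flavone) or be captured by tosylate before the B ring migrates, and the electron-rich rings may be attacked by iodine(III). Fallback: the rearrangement is moved to the open-chain chalcone, where no C2–H elimination path exists. It sets out from 6. Acetylation (Ac2O, pyridine, DMAP, rt) masks the p-methoxyphenol as 3,5-bis(benzyloxy)-2-{(2E)-3-[3-(benzyloxy)-4,5-dimethoxyphenyl]prop-2-enoyl}-4-methoxyphenyl acetate F1. Oxythallation and 1,2-aryl shift with Tl(NO3)3·3H2O in MeOH–CH(OMe)3 at rt should give the acetal rac-3,5-bis(benzyloxy)-2-{2-[3-(benzyloxy)-4,5-dimethoxyphenyl]-3,3-dimethoxypropanoyl}-4-methoxyphenyl acetate F2. HCl in MeOH at reflux then removes the acetate and closes ring C by attack of the phenol on the acetal carbon with loss of methanol. The fallback comes back to the route at 8.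

2. Step 1. Conversion may stay low because the phenoxide is poorly soluble and hindered at the para carbon, persulfate may over-oxidise the ring, and benzyl groups may be partly lost during the hot acidic hydrolysis. Fallback: oxidation to the quinone and reduction in place of the sulfate route. It sets out from 1. Teuber oxidation with Fremy's salt (2.2 equiv, KH2PO4 buffer, acetone–H2O, rt) should give 2-acetyl-3,5-bis(benzyloxy)cyclohexa-2,5-diene-1,4-dione F3. Reduction with Na2S2O4 (EtOAc–H2O, rt) comes back to the route at 3.

3. Step 6. The C2=C3 bond may be over-reduced to the isoflavanone, or debenzylation may stall at the hindered 5-O-benzyl group. Fallback: non-reductive Lewis-acid debenzylation, so that hydrogen never meets the enone. It sets out from 8 and passes through no new compound (F0). BCl3 with pentamethylbenzene as benzyl-cation scavenger in CH2Cl2 at −78 °C, then MeOH quench, should cleave the three benzyl ethers while the low temperature protects the methyl ethers. It comes back to the route at 9.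

**Further compounds**
F1 | step 5 | 3,5-bis(benzyloxy)-2-{(2E)-3-[3-(benzyloxy)-4,5-dimethoxyphenyl]prop-2-enoyl}-4-methoxyphenyl acetate | COc1cc(/C=C/C(=O)c2c(OC(C)=O)cc(OCc3ccccc3)c(OC)c2OCc2ccccc2)cc(OCc2ccccc2)c1OC
F2 | step 5 | rac-3,5-bis(benzyloxy)-2-{2-[3-(benzyloxy)-4,5-dimethoxyphenyl]-3,3-dimethoxypropanoyl}-4-methoxyphenyl acetate (racemate) | COc1cc(C(C(OC)OC)C(=O)c2c(OC(C)=O)cc(OCc3ccccc3)c(OC)c2OCc2ccccc2)cc(OCc2ccccc2)c1OC
F3 | step 1 | 2-acetyl-3,5-bis(benzyloxy)cyclohexa-2,5-diene-1,4-dione | CC(=O)C1=C(OCc2ccccc2)C(=O)C(OCc2ccccc2)=CC1=O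
F0 | step 6 | none | none
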